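At early times the mono adduct in birch climbs fast; watch how soon that climb slows.

| flask | substrate | reagent | temperature | remark | time |
|---|---|---|---|---|---|
| birch | 0.40 M | 0.40 M | 20 °C | the very flask that is asked about, followed so far |  |
| oak | 0.40 M | 0.40 M | 15 °C | run made earlier |  |
| flask | 0.40 M | 0.400 M | 20 °C |  | 3.0 min |

- birch (time / min: mono adduct / %): 0.167: 5.8; 0.500: 11.1; 0.833: 14.6; 1.33: 15.4; 2.00: 16.9; 2.50: 18.3; 3.00: 18.9
- oak (time / min: mono adduct / %): 0.167: 2.8; 0.500: 7.6; 0.833: 11.2; 1.33: 14.0; 2.00: 16.3; 2.50: 15.5; 3.00: 15.9

(standard deviation of a reading: 0.5 percentage points)

- Friday's: at 3.0 min raise the temperature by 10 K, then wait 6.0 min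
- Thursday's: change nothing and wait 6.0 min more
- Saturday's: at 3.0 min take out 90% of the by-product then present, then wait 6.0 min
- Sunday's: at 3.0 min add reagent, 50.0% of the amount charged, then wait 6.0 min

- additions bring no volume worth counting

* mono adduct, in percent of the substrate first charged, at 3.0 min
* the option that brings most further mono adduct ("none" if no option brings more than 2 percentage points) (Friday's / Thursday's / Saturday's / Sunday's / none)
* mono adduct present, in percent of the substrate first charged, after Friday's
* mono adduct present, in percent of the substrate first charged, after Thursday's

Birch is the asked flask itself, so my answer for now is its last reading, 18.9%. Substrate and reagent are charged equally, so if each mono adduct costs one reagent, both stand at the same unspent fraction, a. Write the reagent's balance from the rates: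

early rate = 5.8% in 0.167 min = 0.347 /min
late rate = (18.9% − 16.9%) over the last stretch = 0.0200 /min
a = 81.1%
early rate × a × a = 0.228 /min

The late rate is far lower than that. So I define the working share, the part of the unspent reagent still free to react, as late rate / (early rate × a × a):

working share = 0.0876

On this reckoning, 0.0710 of the reagent charged works and 0.740 sits out of reach. Holding that share, 1/a grows steadily:

1/a after waiting = 1.23 + early rate × share × 6.0 min = 1.42
Thursday's: 29.4%

Saturday's reckons the same if by-product plays no part, and these runs, with no reading of by-product, leave that open. Sunday's raises the unspent reagent, so I scale the gain to 17 percentage points.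

Friday's needs a temperature factor. The first pair of readings gives 50.4%, but that is the weak link: oak's 2.8% carries a scatter of 0.5 points, and the ratio is squared for the rise. The pair at 0.500 min, 11.1% over 7.6%, is steadier:

Friday's: 38.4%, a gain of 19 points

I choose Friday's.

The forecast gives 18.7%, then 20.5% after Thursday's and 25% after Friday's, both lower than mine, and it names Saturday's where I name Friday's: "This fits best with a reversible step or by-product holding back the reaction".

The flask gives 19.3%, 25.9% after Thursday's and 36.9% after Friday's. Friday's brings most, with 18 points against Sunday's 14 points.

    reagent + mono adduct → bis adduct + by-product (k = 0.00473 /M/s, Ea = 50.0 kJ/mol)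
    reagent + other mono adduct → bis adduct + by-product (k = 0.0175 /M/s, Ea = 41.0 kJ/mol)
    substrate + reagent → other mono adduct + by-product (k = 0.00258 /M/s, Ea = 54.0 kJ/mol)
    substrate + reagent → mono adduct + by-product (k = 0.0165 /M/s, Ea = 68.0 kJ/mol)
    reagent + mono adduct → over-reaction product (k = 0.00339 /M/s, Ea = 53.0 kJ/mol)
    reagent ⇌ dormant form (K = 11.4, k = 0.0271 /s, Ea = 69.0 kJ/mol, ΔH = −28.0 kJ/mol)
    (constants at 20 °C)

At 0.291 min the forward step to dormant form uses reagent 4.5 times as fast as the step to mono adduct. At 3.00 min this resting state holds 69.7% of the reagent charged to the flask, and 5.12% is free, a working share of 0.0685. A neighbour flask, charged with 1.6 M of reagent, has 1.17 M dormant at 3.00 min. My share of its unspent reagent, free and dormant together, predicts 6.89% of its charge free, and that neighbour holds 5.77%.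

Readings and results are calculated for substances that don't exist, noise included.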